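**Strategy.** The carbocycle of the chromene-4,7-dione (C4a, C5, C6, C7, C8, C8a) is a dearomatised acylphloroglucinol of alternating polarity: C6 and C8 are the α-carbons of the C7 ketone, C5 and C8a are acyl-level carbons on C4a of the pyranone ring. One operation therefore joins the 1,3-dianion of an acyclic β-keto ester (C6–C7–C8, with C8 carrying lavandulyl and a prenyl ester) to a preformed cis-dimethylpyranone bis-electrophile (C5 acyl chloride, C8a methylsulfanyl): γ-acylation gives C5–C6, addition–elimination gives C8–C8a and the ring. The prenyl ester blocks aromatisation and is then moved onto C8 by stereoablative, ligand-controlled decarboxylative prenylation.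

Key step: step 11

Remark 1: (R)-lavandulol (the natural laevorotatory enantiomer) and the N-propanoyl thiazolidinethione 9 are taken as purchasable.
Remark 2: the bicyclic core is numbered as a chromene (O1, C2, C3, C4, C4a, C5, C6, C7, C8, C8a).
Remark 3: the sense of induction in steps 1 and 12 is catalyst-controlled; in step 1 the catalyst antipode named is the working choice, and its pseudoenantiomer is the remedy if the opposite sense is found; in step 12 whichever ligand antipode gives 18 is taken.

**Step 1**
Reactants: 1 3-phenylglutaric anhydride (4-phenyloxane-2,6-dione)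
Product: 2 (3S)-5-methoxy-5-oxo-3-phenylpentanoic acid
Conditions: MeOH (10 equiv), quinidine-derived bifunctional sulfonamide organocatalyst (10 mol %), MTBE, 23 °C
Reagents that add atoms: methanol (CO)
Why: Bifunctional general-base/hydrogen-bond catalysis makes methanol add to one of the two enantiotopic carbonyl groups of the prochiral anhydride (desymmetrising alcoholysis), which sets the benzylic stereocentre as S.

**Step 2**
Reactants: 2 (3S)-5-methoxy-5-oxo-3-phenylpentanoic acid
Product: 4 7-methyl 1-(3-methylbut-2-en-1-yl) (5S)-3-oxo-5-phenylheptanedioate, via acyl Meldrum's acid 3 (not isolated)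
Conditions: Meldrum's acid, DCC, DMAP, CH2Cl2, 0 to 23 °C; filter; prenol, toluene, 90 °C
Reagents that add atoms: Meldrum's acid (CC1(C)OC(=O)CC(=O)O1); prenol, 3-methylbut-2-en-1-ol (CC(C)=CCO)
Why: C-Acylation of Meldrum's acid by the carbodiimide-activated acid, then thermal loss of acetone and CO2 to an acylketene that prenol traps, is the standard Meldrum's acid route to β-keto esters and does not touch the remote stereocentre.

**Step 3**
Reactants: 5 (R)-lavandulol, (2R)-5-methyl-2-(prop-1-en-2-yl)hex-4-en-1-ol
Product: 6 (R)-lavandulyl iodide, (3R)-3-(iodomethyl)-2,6-dimethylhepta-1,5-diene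
Conditions: PPh3, I2, imidazole, CH2Cl2, 0 °C
Reagents that add atoms: iodine (II)
Why: Appel-type iodination through an alkoxyphosphonium ion and SN2 displacement at the primary carbon (Garegg–Samuelsson conditions) leaves the neighbouring stereocentre untouched and avoids ionisation of the homoallylic system.

**Step 4**
Reactants: 4 7-methyl 1-(3-methylbut-2-en-1-yl) (5S)-3-oxo-5-phenylheptanedioate; 6 (R)-lavandulyl iodide
Product: 7 7-methyl 1-(3-methylbut-2-en-1-yl) (5S)-2-[(2S)-5-methyl-2-(prop-1-en-2-yl)hex-4-en-1-yl]-3-oxo-5-phenylheptanedioate (both C2 epimers)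
Conditions: Cs2CO3, DMF, 23 to 40 °C
Reagents that add atoms: none
Why: Acetoacetic-ester-type C-alkylation of the soft cesium enolate by the primary iodide installs the lavandulyl group at the future C8; the new centre is formed as a mixture on purpose because it is enolised in step 11.

**Step 5**
Reactants: 7 the lavandulylated diester
Product: 8 (3S)-7-[(3-methylbut-2-en-1-yl)oxy]-6-[(2S)-5-methyl-2-(prop-1-en-2-yl)hex-4-en-1-yl]-5,7-dioxo-3-phenylheptanoic acid (both C6 epimers)
Conditions: Me3SnOH, ClCH2CH2Cl, 70 °C; then 1 M HCl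
Reagents that add atoms: trimethyltin hydroxide (C[Sn](C)(C)O)
Why: Trimethyltin hydroxide should hydrolyse the unhindered methyl ester by mild hydroxide transfer while the α-branched prenyl β-keto ester and the alkenes survive, which frees the acid needed as an inert carboxylate in step 11 without base-induced retro-Claisen cleavage.

**Step 6**
Reactants: 9 (4S)-4-benzyl-3-propanoyl-1,3-thiazolidine-2-thione
Product: 10 (2S,3R)-1-[(4S)-4-benzyl-2-sulfanylidene-1,3-thiazolidin-3-yl]-3-hydroxy-2-methylbutan-1-one
Conditions: TiCl4, i-Pr2NEt, NMP, CH2Cl2, 0 °C; MeCHO, −78 to 0 °C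
Reagents that add atoms: acetaldehyde (CC=O)
Why: The titanium-enolate aldol reaction of the thiazolidinethione (Crimmins conditions) runs through the Z-enolate and a non-chelated chair transition state in which the benzyl group of the auxiliary shields one enolate face, giving the Evans syn adduct and so setting both methyl-bearing centres of the later pyranone.

**Step 7**
Reactants: 10 the syn aldol adduct
Product: 11 tert-butyl (4S,5R)-5-hydroxy-4-methyl-3-oxohexanoate
Conditions: KO2CCH2CO2t-Bu, MgCl2, imidazole, THF, 23 °C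
Reagents that add atoms: potassium tert-butyl malonate ([K+].[O-]C(=O)CC(=O)OC(C)(C)C)
Why: The N-acyl thiazolidinethione is an active amide that the magnesium malonate half-ester displaces in a decarboxylative Claisen condensation (Masamune–Brooks type) under almost neutral conditions, so the free hydroxyl and the α-stereocentre survive and the tert-butyl ester blocks lactonisation.

**Step 8**
Reactants: 11 tert-butyl (4S,5R)-5-hydroxy-4-methyl-3-oxohexanoate
Product: 13 tert-butyl (2R,3S)-2,3-dimethyl-6-(methylsulfanyl)-4-oxo-3,4-dihydro-2H-pyran-5-carboxylate, via ketene dithioacetal 12 (not isolated)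
Conditions: K2CO3, CS2, DMF, 0 °C; MeI (2.1 equiv); then DBU, 40 °C
Reagents that add atoms: carbon disulfide (S=C=S); iodomethane (CI)
Why: Dithiocarboxylation and double S-methylation of the active methylene give the α-oxoketene dithioacetal, and the δ-hydroxyl then displaces one methylsulfanyl group by 6-endo-trig addition–elimination (the aliphatic counterpart of the 2-(methylsulfanyl)chromone synthesis), leaving both stereocentres untouched.

**Step 9**
Reactants: 13 the pyranone tert-butyl ester
Product: 14 (2R,3S)-2,3-dimethyl-6-(methylsulfanyl)-4-oxo-3,4-dihydro-2H-pyran-5-carboxylic acid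
Conditions: TFA, CH2Cl2, 0 to 23 °C
Reagents that add atoms: none
Why: Acidolysis of the tert-butyl ester through the tert-butyl cation leaves the push–pull ketene O,S-acetal intact, and the acid should not decarboxylate because its α-carbon is sp2.

**Step 10**
Reactants: 14 the pyranone acid
Product: 15 (2R,3S)-2,3-dimethyl-6-(methylsulfanyl)-4-oxo-3,4-dihydro-2H-pyran-5-carbonyl chloride
Conditions: (COCl)2, DMF (cat.), CH2Cl2, 0 to 23 °C; evaporate, use crude
Reagents that add atoms: oxalyl chloride (ClC(=O)C(Cl)=O)
Why: Vilsmeier-type activation with catalytic DMF turns the acid into the acid chloride, which cannot form a ketene and keeps the C3 stereocentre because no base is present.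

**Step 11**
Reactants: 8 the keto acid; 15 the pyranone acid chloride
Product: 17 3-methylbut-2-en-1-yl (2R,3S)-6-[(1S)-2-carboxy-1-phenylethyl]-5-hydroxy-2,3-dimethyl-8-[(2S)-5-methyl-2-(prop-1-en-2-yl)hex-4-en-1-yl]-4,7-dioxo-3,4,7,8-tetrahydro-2H-chromene-8-carboxylate (both C8 epimers), via open-chain diketo ester 16 (not isolated)
Conditions: 8 (2.0 equiv, excess recoverable), LiN(i-Pr)2 (6.2 equiv), THF, −78 to 0 °C; 15 (1.0 equiv), −78 °C; then 23 °C; 1 M HCl
Reagents that add atoms: none
Why: Three equivalents of base per molecule of 8 give its carboxylate/β-keto ester dianion (a Huckin–Weiler dianion), whose terminal γ-carbon (future C6) is C-acylated by the acid chloride to form C5–C6, and on warming the ester-bearing α-carbon (future C8) adds to the sulfur-bearing C8a of the pyranone and expels methanethiolate to form C8–C8a. The closest known reaction type is the formal [3+3] cyclocondensation of β-keto ester 1,3-dianions, or their 1,3-bis(silyl enol ether) equivalents, with 1,3-dielectrophiles such as α-oxoketene dithioacetals. The carbocycle closes in the 6-endo-trig mode by addition–elimination at the C8a=C4a bond. The new quaternary centre C8 (lavandulyl against prenyl ester) is formed without control on purpose, because step 12 erases and resets it; all other stereocentres are spectators, and the epimerisable C3 should be protected by the low temperature and by the vinylogous-carbonate character of the C4 ketone. The step needs acylation at C6 before C8, attack at the acyl chloride and not at C4 or C8a, and C- rather than O-cyclisation; these should follow from the charge-localised γ-carbanion, the far higher electrophilicity of the acyl chloride and the soft sulfur-substituted acceptor facing lithium-bound oxygens, while the side chain as a carboxylate is the least nucleophilic site and cannot be enolised, and the C8 ester stops the product from aromatising.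

**Step 12**
Reactants: 17 the C8 prenyl ester
Product: 18 (3S)-3-[(2R,3S,8S)-5-hydroxy-2,3-dimethyl-8-(3-methylbut-2-en-1-yl)-8-[(2S)-5-methyl-2-(prop-1-en-2-yl)hex-4-en-1-yl]-4,7-dioxo-3,4,7,8-tetrahydro-2H-chromen-6-yl]-3-phenylpropanoic acid (target)
Conditions: Pd2(dba)3·CHCl3 (2.5 mol %, zerovalent palladium), DACH-phenyl Trost ligand (7.5 mol %, the enantiomer that delivers the drawn C8 configuration), Et3N (2.5 equiv), THF, 23 °C; dilute KHSO4 work-up
Reagents that add atoms: none
Why: Zerovalent palladium ionises the prenyl ester, the C8 carboxylate loses CO2 to a planar acylphloroglucinolate (stereoablation), and this soft nucleophile should attack the unsubstituted terminus of the π-prenyl ligand at C8 from the face left open by the chiral ligand pocket (Tsuji–Trost-type decarboxylative asymmetric allylic alkylation), which sets C8 as S while reversible O-prenylation funnels to the C-prenylated product.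

**Compound list**

1 | 3-phenylglutaric anhydride (4-phenyloxane-2,6-dione) | O=C1CC(c2ccccc2)CC(=O)O1 | starting material
2 | (3S)-5-methoxy-5-oxo-3-phenylpentanoic acid | OC(=O)C[C@@H](CC(=O)OC)c1ccccc1 | intermediate
3 | methyl (3S)-5-(2,2-dimethyl-4,6-dioxo-1,3-dioxan-5-yl)-5-oxo-3-phenylpentanoate (acyl Meldrum's acid) | O=C1OC(C)(C)OC(=O)C1C(=O)C[C@@H](CC(=O)OC)c1ccccc1 | intermediate
4 | 7-methyl 1-(3-methylbut-2-en-1-yl) (5S)-3-oxo-5-phenylheptanedioate | CC(C)=CCOC(=O)CC(=O)C[C@@H](CC(=O)OC)c1ccccc1 | intermediate
5 | (R)-lavandulol, (2R)-5-methyl-2-(prop-1-en-2-yl)hex-4-en-1-ol | OC[C@H](CC=C(C)C)C(C)=C | starting material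
6 | (R)-lavandulyl iodide, (3R)-3-(iodomethyl)-2,6-dimethylhepta-1,5-diene | IC[C@H](CC=C(C)C)C(C)=C | intermediate
7 | 7-methyl 1-(3-methylbut-2-en-1-yl) (5S)-2-[(2S)-5-methyl-2-(prop-1-en-2-yl)hex-4-en-1-yl]-3-oxo-5-phenylheptanedioate (both C2 epimers) | CC(C)=CCOC(=O)C(C[C@H](CC=C(C)C)C(C)=C)C(=O)C[C@@H](CC(=O)OC)c1ccccc1 | intermediate
8 | (3S)-7-[(3-methylbut-2-en-1-yl)oxy]-6-[(2S)-5-methyl-2-(prop-1-en-2-yl)hex-4-en-1-yl]-5,7-dioxo-3-phenylheptanoic acid (both C6 epimers) | CC(C)=CCOC(=O)C(C[C@H](CC=C(C)C)C(C)=C)C(=O)C[C@@H](CC(=O)O)c1ccccc1 | intermediate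
9 | (4S)-4-benzyl-3-propanoyl-1,3-thiazolidine-2-thione | CCC(=O)N1[C@@H](Cc2ccccc2)CSC1=S | starting material
10 | (2S,3R)-1-[(4S)-4-benzyl-2-sulfanylidene-1,3-thiazolidin-3-yl]-3-hydroxy-2-methylbutan-1-one | O[C@H](C)[C@H](C)C(=O)N1[C@@H](Cc2ccccc2)CSC1=S | intermediate
11 | tert-butyl (4S,5R)-5-hydroxy-4-methyl-3-oxohexanoate | O[C@H](C)[C@H](C)C(=O)CC(=O)OC(C)(C)C | intermediate
12 | tert-butyl (4S,5R)-2-[bis(methylsulfanyl)methylidene]-5-hydroxy-4-methyl-3-oxohexanoate (ketene dithioacetal) | O[C@H](C)[C@H](C)C(=O)C(=C(SC)SC)C(=O)OC(C)(C)C | intermediate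
13 | tert-butyl (2R,3S)-2,3-dimethyl-6-(methylsulfanyl)-4-oxo-3,4-dihydro-2H-pyran-5-carboxylate | CC(C)(C)OC(=O)C1=C(SC)O[C@H](C)[C@H](C)C1=O | intermediate
14 | (2R,3S)-2,3-dimethyl-6-(methylsulfanyl)-4-oxo-3,4-dihydro-2H-pyran-5-carboxylic acid | OC(=O)C1=C(SC)O[C@H](C)[C@H](C)C1=O | intermediate
15 | (2R,3S)-2,3-dimethyl-6-(methylsulfanyl)-4-oxo-3,4-dihydro-2H-pyran-5-carbonyl chloride | ClC(=O)C1=C(SC)O[C@H](C)[C@H](C)C1=O | intermediate
16 | (3R)-4-[(2R,3S)-2,3-dimethyl-6-(methylsulfanyl)-4-oxo-3,4-dihydro-2H-pyran-5-carbonyl]-7-[(3-methylbut-2-en-1-yl)oxy]-6-[(2S)-5-methyl-2-(prop-1-en-2-yl)hex-4-en-1-yl]-5,7-dioxo-3-phenylheptanoic acid (open-chain diketo ester; C4 and C6 epimers, largely enolised) | CC(C)=CCOC(=O)C(C[C@H](CC=C(C)C)C(C)=C)C(=O)C([C@@H](CC(=O)O)c1ccccc1)C(=O)C1=C(SC)O[C@H](C)[C@H](C)C1=O | intermediate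
17 | 3-methylbut-2-en-1-yl (2R,3S)-6-[(1S)-2-carboxy-1-phenylethyl]-5-hydroxy-2,3-dimethyl-8-[(2S)-5-methyl-2-(prop-1-en-2-yl)hex-4-en-1-yl]-4,7-dioxo-3,4,7,8-tetrahydro-2H-chromene-8-carboxylate (both C8 epimers) | C=C(C)[C@@H](CC=C(C)C)CC1(C(=O)OCC=C(C)C)C(=O)C([C@@H](CC(=O)O)c2ccccc2)=C(O)C2=C1O[C@H](C)[C@H](C)C2=O | intermediate
18 | (3S)-3-[(2R,3S,8S)-5-hydroxy-2,3-dimethyl-8-(3-methylbut-2-en-1-yl)-8-[(2S)-5-methyl-2-(prop-1-en-2-yl)hex-4-en-1-yl]-4,7-dioxo-3,4,7,8-tetrahydro-2H-chromen-6-yl]-3-phenylpropanoic acid | C=C(C)[C@@H](CC=C(C)C)C[C@]1(CC=C(C)C)C(=O)C([C@@H](CC(=O)O)c2ccccc2)=C(O)C2=C1O[C@H](C)[C@H](C)C2=O | target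

**Totals and risks**

Total step count: 12. Longest linear sequence: 7 steps (9 → 10 → 11 → 13 → 14 → 15 → 17 → 18, steps 6 to 12).

Steps most likely to fail:

Step 11. Proton transfer between the acylated intermediate and unreacted polyanion, ring closure through oxygen instead of carbon, or epimerisation next to the pyranone ketone under the strongly basic conditions may erode the one-pot annulation. The fallback sets out from 8 and 15 and comes back at 17, and separates the two bond formations under non-basic and then mildly basic conditions. Compound 8 is persilylated (Me3SiCl, Et3N; then LiN(i-Pr)2, Me3SiCl, −78 °C) to the tris(trimethylsilyl) dienol ether F1. F1 and 15 are combined without base in CH2Cl2 (−78 to 20 °C, Mukaiyama-type γ-acylation), and aqueous work-up gives 16, now isolated. DBU in MeCN then closes the ring to 17.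

Step 12. Insufficient facial discrimination at C8, or prenyl transfer to oxygen, to C6 or through the substituted allyl terminus, may give the wrong isomers. The fallback sets out from 17 and comes back at 18. Pd(PPh3)4 (zerovalent palladium) and morpholine remove the prenyl ester with loss of CO2 and give the aromatic acylphloroglucinol acid F2. Dearomative C8-prenylation with prenyl bromide under chiral phase-transfer conditions (aqueous KOH, toluene, N-(9-anthracenylmethyl)cinchonidinium bromide, 0 °C) then gives 18, with chromatographic removal of the C8 epimer.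

Step 8. Xanthate formation at the free hydroxyl, retro-aldol cleavage or epimerisation next to the ketone may compete during the one-pot dithiocarboxylation and cyclisation. The fallback sets out from 11 and comes back at 12, which closes to 13. The hydroxyl is masked with t-BuMe2SiOTf and 2,6-lutidine to give the silyl ether F3. K2CO3, CS2 and MeI in DMF give the silylated ketene dithioacetal F4. HF·pyridine in MeCN removes the silyl group and liberates 12, which cyclises to 13 on brief treatment with Et3N.

Further compounds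
F1 | step 11 | trimethylsilyl (3R)-7-[(3-methylbut-2-en-1-yl)oxy]-6-[(2S)-5-methyl-2-(prop-1-en-2-yl)hex-4-en-1-yl]-3-phenyl-5,7-bis[(trimethylsilyl)oxy]hepta-4,6-dienoate | CC(C)=CCOC(O[Si](C)(C)C)=C(C[C@H](CC=C(C)C)C(C)=C)C(O[Si](C)(C)C)=C[C@@H](CC(=O)O[Si](C)(C)C)c1ccccc1
F2 | step 12 | (3S)-3-[(2R,3S)-5,7-dihydroxy-2,3-dimethyl-8-[(2S)-5-methyl-2-(prop-1-en-2-yl)hex-4-en-1-yl]-4-oxo-3,4-dihydro-2H-chromen-6-yl]-3-phenylpropanoic acid | C=C(C)[C@@H](CC=C(C)C)Cc1c(O)c([C@@H](CC(=O)O)c2ccccc2)c(O)c2c1O[C@H](C)[C@H](C)C2=O
F3 | step 8 | tert-butyl (4S,5R)-5-[(tert-butyldimethylsilyl)oxy]-4-methyl-3-oxohexanoate | CC(C)(C)[Si](C)(C)O[C@H](C)[C@H](C)C(=O)CC(=O)OC(C)(C)C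
F4 | step 8 | tert-butyl (4S,5R)-2-[bis(methylsulfanyl)methylidene]-5-[(tert-butyldimethylsilyl)oxy]-4-methyl-3-oxohexanoate | CC(C)(C)[Si](C)(C)O[C@H](C)[C@H](C)C(=O)C(=C(SC)SC)C(=O)OC(C)(C)C
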